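I began from what a catalyst should leave unchanged, its own concentration: I took c_catalyst as an invariant of each flask and looked for a clock built on it.

| flask | substrate | partner | catalyst | remark | time |
|---|---|---|---|---|---|
| south-east | 0.10 M | 2 equiv | 0.21 mol% | run made earlier |  |
| south | 0.10 M | 2 equiv | 0.72 mol% | run made earlier |  |
| west | 0.10 M | 2.4 equiv | 1 mol% | run made earlier |  |
| Saturday's | 0.030 M | 0.500 equiv | 0.3 mol% |  | 8.0 min |
| Thursday's | 0.40 M | 2.00 equiv | 1 mol% |  | 8.0 min |
| Wednesday's | 0.15 M | 0.500 equiv | 1 mol% |  | 8.0 min |
| Tuesday's | 0.10 M | 2.00 equiv | 1 mol% |  | 8.0 min |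
| Friday's | 0.10 M | 6.00 equiv | 0.25 mol% |  | 8.0 min |

- south-east (time / min: target / %, isomer of the product / %): 0.417: 13, 0; 0.833: 18, 1; 1.50: 23, 2; 3.00: 32, 2; 6.00: 31, 3
- south (time / min: target / %, isomer of the product / %): 0.417: 11, 3; 0.833: 17, 1; 1.50: 23, 0; 3.00: 30, 4; 6.00: 28, 7
- west (time / min: target / %, isomer of the product / %): 0.500: 10, 0; 1.33: 29, 5; 2.50: 32, 1; 4.00: 34, 6; 6.00: 33, 10

(scatter of a reading: 2 percentage points)

1. all flasks from highest to lowest share of target in all that became target or isomer of the product, at 8.0 min (Saturday's / Thursday's / Wednesday's / Tuesday's / Friday's)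
2. the share of target in all that became target or isomer of the product of the flask you put first, at 8.0 min
3. the share of target in all that became target or isomer of the product of the flask you put last, at 8.0 min

- the numbers in the tables scatter by 2 percentage points (one standard deviation)

I read the tables down their last rows. In the west run target stood at 32% at 2.50 min and at 33% at 6.00 min, while isomer of the product reached 10%. So I treated target as a near-steady pool leaking to isomer of the product, a pseudo-first-order loss at fixed c_catalyst. Then c_isomer/c_target equals κ·c_catalyst·t, a product I called the exposure E, and the share of target is 1/(1+E).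

The west run's last row gave 50.5 /M/min for κ, the isomer formed per unit of target, per unit of c_catalyst and per minute. I tried it on the other last rows. For the south run it predicted 6.11% against a reading of 7%, and for the south-east run 1.97% against 3%. The gaps were 0.89 percentage points and 1 point, with a scatter of 2 points. The earlier runs each stood at 0.10 M, so taking κ on c_catalyst rather than on the loading was my assumption.

For 8.0 min I reckoned E = 0.0364 for Saturday's, a share of 96.5%. My shares for Friday's, Tuesday's and Wednesday's came to 90.8%, 71.2% and 62.3%. For Thursday's I reckoned E = 1.62, a share of 38.2%.

The forecast, holding that “the isomerisation scales with absolute catalyst concentration”, gave Saturday's > Friday's > Tuesday's > Wednesday's > Thursday's, with 97% (93% to 99.5%) first and 30% (15% to 50%) last, which is my order but a last share lower than mine.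

The flasks gave Saturday's > Friday's > Tuesday's > Wednesday's > Thursday's, with 91.1% first and 37.3% last.

    target + catalyst ⇌ isomer of the product + catalyst, rate k1*[catalyst]*[target] forward; the back reaction follows from the equilibrium constant (k = 45.9 /M/min)
    substrate + partner ⇌ isomer of the product (K = 14.0 /M, k = 0.0302 /M/min)
    partner → decomposed reagent (k = 0.0484 /min)
    substrate + partner ⇌ target (K = 4.00 /M, k = 1.37 /M/min)

In Thursday's, target stood at 41.3% at 4.00 min and fell to 28.6% by 8.00 min while isomer of the product rose to 48.1%, a ratio of 1.68 against my E of 1.62. Saturday's showed a ratio of 0.0981 against E = 0.0364. In Saturday's the direct turning of substrate + partner into isomer of the product ran beside the catalysed step while target stood at 3.75%, and isomer of the product went from 0.191% at 4.00 min to 0.368% at 8.00 min.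

All runs are calculated for substances that don't exist.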